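## Retrosynthetic overview
1. The C5–OH is installed last, by reagent-controlled oxidation of the α′-dienolate of the vinylogous ester. The CO2H comes from the terminal isopropylidene by allylic C–H oxidation followed by aldehyde oxidation.
2. The tertiary carbinol is cut at its C–CH3 bond: non-chelation methyl addition to a 2-acyl-tetrahydrobenzofuranone.
3. The C2–O bond, the dihydrofuran ring and the first stereocentre come from a metal-free oxidative cycloetherification of a 2-(3-oxoalkyl)cyclohexane-1,3-dione. A chiral quaternary ammonium hypoiodite catalyses it, in the same pot as the Michael addition that makes the triketone.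
4. The vinyl ketone comes from geranylacetone by Mannich methylenation. The 6E olefin is bought. The 2E enoic acid geometry is set by the E-selective allylic oxidation in step 4.
5. Ring order: the carbocycle is bought as cyclohexane-1,3-dione, and the dihydrofuran is the only ring formed (step 2).

Assumption: the sense of induction of the camphor-derived oxaziridine (step 6) on its untested substrate is taken by analogy with tetralone-type enolates. It is available as either antipode, so the antipode is swapped if the sense turns out opposite. The ammonium iodide (step 2) is also available as either antipode, and the one that furnishes (2S)-9 is used.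

## Route

Step 1
Reactants: 1 geranylacetone
Product: 5 (6E)-7,11-dimethyldodeca-1,6,10-trien-3-one, via lithium enolate 2 (not isolated), via Mannich base 3 (not isolated), via methiodide 4 (not isolated)
Conditions: LDA (commercial solution, 1.05 equiv), THF, −78 °C; CH2=NMe2+ I−, −78 °C → rt; crude: MeI, Et2O, rt; then aq NaHCO3/CH2Cl2, rt
Reagents that add atoms: N,N-dimethylmethyleneiminium iodide (Eschenmoser's salt), C=[N+](C)C.[I-]
Why: Kinetic deprotonation at the methyl group, Mannich reaction with Eschenmoser's salt and Hofmann-type elimination of the quaternised amine is the standard regiocontrolled α-methylenation of a methyl ketone; no stereocentre is formed and the E-olefin is untouched.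

Step 2
Reactants: 5 (6E)-7,11-dimethyldodeca-1,6,10-trien-3-one; 6 cyclohexane-1,3-dione
Product: 9 (2S)-2-[(4E)-5,9-dimethyldeca-4,8-dienoyl]-3,5,6,7-tetrahydro-1-benzofuran-4(2H)-one, via triketone 7 (not isolated), via iodo triketone 8 (not isolated)
Conditions: the appropriate enantiomer of homochiral N-spiro bis(3,3′-diaryl-binaphthyl)azepinium iodide [Ar = 3,5-(CF3)2C6H3] (10 mol %), K2CO3 (5 mol %), PhMe/H2O, rt; then 30 % H2O2 (2 equiv), 0 °C
Reagents that add atoms: none
Why: Proposed new method: the phase-transfer Michael adduct 7 is a vinylogous carboxylic acid (pKa about 5) that pairs as its enolate with the chiral cation and also buffers the medium; hypoiodite made from the catalyst iodide and H2O2 iodinates this enolate reversibly, so I+ is kept away from the chain olefins; the enolate oxygen enolises the side-chain ketone only towards the future C2 through a six-membered proton shuttle, which places iodine there (8); because α-iodo ketones racemise by iodide exchange, the 5-exo-tet O-alkylation inside the contact ion pair picks one enantiomer, closes the dihydrofuran, sets C2 as S and returns iodide; the closest known reactions are the chiral ammonium hypoiodite-catalysed oxidative cycloetherification of ketophenols to 2-acyl-2,3-dihydrobenzofurans, the related oxylactonisation of keto acids and the racemic I2/base cyclisation of 1,3-dione/enone Michael adducts, none of which joins a 1,3-dione enol nucleophile and a plain dialkyl ketone to a chiral hypoiodite.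

Step 3
Reactants: 9 (2S)-2-[(4E)-5,9-dimethyldeca-4,8-dienoyl]-3,5,6,7-tetrahydro-1-benzofuran-4(2H)-one
Product: 10 (2S)-2-[(2S,5E)-2-hydroxy-6,10-dimethylundeca-5,9-dien-2-yl]-3,5,6,7-tetrahydro-1-benzofuran-4(2H)-one
Conditions: MeLi, ClTi(OiPr)3, Et2O, −40 °C; then 9, CH2Cl2, −30 °C → rt; aq NH4F
Reagents that add atoms: methyltitanium triisopropoxide, C[Ti](OC(C)C)(OC(C)C)OC(C)C, made in the flask from methyllithium, [Li]C, and chlorotitanium triisopropoxide, CC(C)O[Ti](Cl)(OC(C)C)OC(C)C
Why: The non-basic, weakly Lewis acidic titanium reagent adds only to the α-oxy ketone (the vinylogous ester is inert and C2 is not enolised), and since the ring oxygen is a vinylogous ester oxygen too electron-poor to chelate, the polar Felkin–Anh and Cornforth models agree on attack anti to C2–O past the C2–H, which gives the S carbinol (1,2-addition under non-chelation control).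

Step 4
Reactants: 10 (2S)-2-[(2S,5E)-2-hydroxy-6,10-dimethylundeca-5,9-dien-2-yl]-3,5,6,7-tetrahydro-1-benzofuran-4(2H)-one
Product: 12 (2E,6E,10S)-10-hydroxy-2,6-dimethyl-10-[(2S)-4-oxo-2,3,4,5,6,7-hexahydro-1-benzofuran-2-yl]undeca-2,6-dienal, via allylic alcohol 11 (not isolated)
Conditions: SeO2 (0.3 equiv), t-BuOOH (2.5 equiv), salicylic acid (0.1 equiv), CH2Cl2, 0 °C → rt; crude: MnO2, CH2Cl2, rt
Reagents that add atoms: tert-butyl hydroperoxide, CC(C)(C)OO (terminal oxygen source, relayed by catalytic SeO2)
Why: The SeO2/TBHP allylic oxidation (ene reaction then [2,3]-shift) prefers the E-methyl of the terminal isopropylidene in farnesyl-type chains, and MnO2 converges the alcohol/aldehyde mixture to the E-enal while leaving the tertiary alcohol and both stereocentres alone.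

Step 5
Reactants: 12 (2E,6E,10S)-10-hydroxy-2,6-dimethyl-10-[(2S)-4-oxo-2,3,4,5,6,7-hexahydro-1-benzofuran-2-yl]undeca-2,6-dienal
Product: 13 (2E,6E,10S)-10-hydroxy-2,6-dimethyl-10-[(2S)-4-oxo-2,3,4,5,6,7-hexahydro-1-benzofuran-2-yl]undeca-2,6-dienoic acid
Conditions: NaClO2, NaH2PO4, 2-methyl-2-butene, t-BuOH/H2O, 0 °C → rt
Reagents that add atoms: sodium chlorite, [Na+].[O-]Cl=O
Why: The Pinnick oxidation is aldehyde-selective, keeps the E-geometry, and with the HOCl scavenger spares the trisubstituted olefin, the enol ether and the tertiary alcohol.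

Step 6
Reactants: 13 (2E,6E,10S)-10-hydroxy-2,6-dimethyl-10-[(2S)-4-oxo-2,3,4,5,6,7-hexahydro-1-benzofuran-2-yl]undeca-2,6-dienoic acid
Product: 15 (2E,6E,10S)-10-hydroxy-10-[(2S,5R)-5-hydroxy-4-oxo-2,3,4,5,6,7-hexahydro-1-benzofuran-2-yl]-2,6-dimethylundeca-2,6-dienoic acid, via trilithium dienolate 14 (not isolated)
Conditions: LDA (commercial solution, 3.3 equiv), THF, −78 °C; (+)-[(8,8-dichlorocamphoryl)sulfonyl]oxaziridine (1.5 equiv), −78 °C; AcOH, −78 °C
Reagents that add atoms: (+)-[(8,8-dichlorocamphoryl)sulfonyl]oxaziridine, CC1(C)[C@@H]2CC[C@]13CS(=O)(=O)N4O[C@@]34C2(Cl)Cl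
Why: After the acid and the alcohol are deprotonated, LDA removes the kinetic α′-proton (C5) of the vinylogous ester, and the Davis oxidation of this cross-conjugated dienolate transfers oxygen under reagent control (the remote C2 and C10 centres exert no bias) to give 5R, while the olefins are inert to the oxaziridine at −78 °C and the cold acidic quench keeps the acyloin from epimerising.

## Compound list
1 | geranylacetone, (5E)-6,10-dimethylundeca-5,9-dien-2-one | CC(=O)CC/C=C(\C)CCC=C(C)C | starting material
2 | kinetic lithium enolate of 1 (terminal enolate) | C=C(O[Li])CC/C=C(\C)CCC=C(C)C | intermediate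
3 | (6E)-1-(dimethylamino)-7,11-dimethyldodeca-6,10-dien-3-one (Mannich base) | CN(C)CCC(=O)CC/C=C(\C)CCC=C(C)C | intermediate
4 | (6E)-N,N,N,7,11-pentamethyl-3-oxododeca-6,10-dien-1-aminium iodide (methiodide) | C[N+](C)(C)CCC(=O)CC/C=C(\C)CCC=C(C)C.[I-] | intermediate
5 | (6E)-7,11-dimethyldodeca-1,6,10-trien-3-one (vinyl ketone) | C=CC(=O)CC/C=C(\C)CCC=C(C)C | intermediate
6 | cyclohexane-1,3-dione | O=C1CCCC(=O)C1 | starting material
7 | 2-[(6E)-7,11-dimethyl-3-oxododeca-6,10-dien-1-yl]cyclohexane-1,3-dione (triketone) | O=C1CCCC(=O)C1CCC(=O)CC/C=C(\C)CCC=C(C)C | intermediate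
8 | 2-[(6E)-2-iodo-7,11-dimethyl-3-oxododeca-6,10-dien-1-yl]cyclohexane-1,3-dione (C–I centre configurationally labile) | O=C1CCCC(=O)C1CC(I)C(=O)CC/C=C(\C)CCC=C(C)C | intermediate
9 | (2S)-2-[(4E)-5,9-dimethyldeca-4,8-dienoyl]-3,5,6,7-tetrahydro-1-benzofuran-4(2H)-one | C/C(=C\CCC(=O)[C@@H]1CC2=C(CCCC2=O)O1)CCC=C(C)C | intermediate
10 | (2S)-2-[(2S,5E)-2-hydroxy-6,10-dimethylundeca-5,9-dien-2-yl]-3,5,6,7-tetrahydro-1-benzofuran-4(2H)-one | C/C(=C\CC[C@](C)(O)[C@@H]1CC2=C(CCCC2=O)O1)CCC=C(C)C | intermediate
11 | (2S)-2-[(2S,5E,9E)-2,11-dihydroxy-6,10-dimethylundeca-5,9-dien-2-yl]-3,5,6,7-tetrahydro-1-benzofuran-4(2H)-one | C/C(=C\CC[C@](C)(O)[C@@H]1CC2=C(CCCC2=O)O1)CC/C=C(\C)CO | intermediate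
12 | (2E,6E,10S)-10-hydroxy-2,6-dimethyl-10-[(2S)-4-oxo-2,3,4,5,6,7-hexahydro-1-benzofuran-2-yl]undeca-2,6-dienal | C/C(=C\CC[C@](C)(O)[C@@H]1CC2=C(CCCC2=O)O1)CC/C=C(\C)C=O | intermediate
13 | (2E,6E,10S)-10-hydroxy-2,6-dimethyl-10-[(2S)-4-oxo-2,3,4,5,6,7-hexahydro-1-benzofuran-2-yl]undeca-2,6-dienoic acid | C/C(=C\CC[C@](C)(O)[C@@H]1CC2=C(CCCC2=O)O1)CC/C=C(\C)C(=O)O | intermediate
14 | trilithium salt of 13 (carboxylate, tertiary alkoxide, C4–C5 dienolate) | C/C(=C\CC[C@](C)(O[Li])[C@@H]1CC2=C(CCC=C2O[Li])O1)CC/C=C(\C)C(=O)O[Li] | intermediate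
15 | (2E,6E,10S)-10-hydroxy-10-[(2S,5R)-5-hydroxy-4-oxo-2,3,4,5,6,7-hexahydro-1-benzofuran-2-yl]-2,6-dimethylundeca-2,6-dienoic acid (CNP0117600.1) | C/C(=C\CC[C@](C)(O)[C@@H]1CC2=C(CC[C@@H](O)C2=O)O1)CC/C=C(\C)C(=O)O | target

## Step count and risks
Total steps: 6. Longest linear sequence: 6 (1 → 15).

**First risk: step 2, the new reaction.**
- Failure modes: low ee with a plain dialkyl ketone, iodination on the chain side of the ketone, over-oxidation to the furan, or attack of I+ on the chain olefins.
- The fallback uses only known chemistry. It sets out from 6 and comes back at 10, so it also by-passes step 3, and it fixes the C2/carbinol pair stereospecifically from olefin geometry.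
- Bought, achiral (2Z,6E)-farnesol F1 undergoes Sharpless asymmetric epoxidation (Ti(OiPr)4, D-(−)-diethyl tartrate, t-BuOOH, 4 Å MS, −20 °C) to the cis-epoxy alcohol F2.
- Parikh–Doering oxidation then gives the epoxy aldehyde F3.
- Three-component reductive alkylation of 6 with F3 and Hantzsch ester (catalytic proline) passes through the Knoevenagel alkylidene dione F4 to the epoxy dione F5.
- K2CO3/MeOH then triggers 5-exo-tet opening at the less substituted epoxide carbon with inversion. From the (2R,3S)-epoxide this gives exactly the (2S, carbinol S) pair of 10.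

**Second risk: step 3.**
- Failure modes: the titanium reagent may add sluggishly to a dialkyl ketone, and the 1,2-induction may be modest. Any chelation would give the wrong carbinol epimer.
- The fallback sets out from 9 and comes back at 10. It gives up substrate control for external catalyst control.
- It is a catalytic asymmetric methylation of the ketone with Me2Zn/Ti(OiPr)4 and 10 mol % of a trans-cyclohexane-1,2-diamine bis(hydroxycamphorsulfonamide) ligand. The ligand antipode is picked so that methyl reaches the face leading to the S carbinol.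
- New compounds: none F0.

**Third risk: step 6.**
- Failure modes: reagent control at a secondary position of a cyclic dienolate may give only a modest C5 ratio, and the trianion may be poorly soluble.
- The fallback sets out from 13 and comes back at 15. It replaces enolate oxidation by a catalytic asymmetric Rubottom sequence.
- LDA (3.3 equiv) and TBSCl (2.2 equiv) give the bis-silyl compound F6 (TBS ester and 4-silyloxy diene).
- Shi epoxidation follows (D-fructose-derived ketone 30 mol %, Oxone 1.1 equiv, pH 10.5 buffer, MeCN/dimethoxymethane, −5 °C). It attacks the far more electron-rich silyloxy diene ahead of the one remaining isolated olefin.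
- By the spiro model for 1-substituted cyclohexenes, oxygen arrives on the face that gives 5R. Silyl migration and ester hydrolysis in the buffer then give the 5-O-TBS acid F7.
- HF·pyridine frees 15.

## Further compounds
F1 | step 2 | (2Z,6E)-3,7,11-trimethyldodeca-2,6,10-trien-1-ol, (2Z,6E)-farnesol | CC(C)=CCC/C(C)=C/CC/C(C)=C\CO
F2 | step 2 | {(2R,3S)-3-[(3E)-4,8-dimethylnona-3,7-dien-1-yl]-3-methyloxiran-2-yl}methanol | CC(C)=CCC/C(C)=C/CC[C@]1(C)O[C@@H]1CO
F3 | step 2 | (2S,3S)-3-[(3E)-4,8-dimethylnona-3,7-dien-1-yl]-3-methyloxirane-2-carbaldehyde | CC(C)=CCC/C(C)=C/CC[C@]1(C)O[C@@H]1C=O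
F4 | step 2 | 2-({(2R,3S)-3-[(3E)-4,8-dimethylnona-3,7-dien-1-yl]-3-methyloxiran-2-yl}methylidene)cyclohexane-1,3-dione | CC(C)=CCC/C(C)=C/CC[C@]1(C)O[C@@H]1C=C2C(=O)CCCC2=O
F5 | step 2 | 2-({(2R,3S)-3-[(3E)-4,8-dimethylnona-3,7-dien-1-yl]-3-methyloxiran-2-yl}methyl)cyclohexane-1,3-dione | CC(C)=CCC/C(C)=C/CC[C@]1(C)O[C@@H]1CC2C(=O)CCCC2=O
F0 | step 3 | none | none
F6 | step 6 | tert-butyldimethylsilyl (2E,6E,10S)-10-{(2S)-4-[(tert-butyldimethylsilyl)oxy]-2,3,6,7-tetrahydro-1-benzofuran-2-yl}-10-hydroxy-2,6-dimethylundeca-2,6-dienoate | C/C(=C\CC[C@](C)(O)[C@@H]1CC2=C(CCC=C2O[Si](C)(C)C(C)(C)C)O1)CC/C=C(\C)C(=O)O[Si](C)(C)C(C)(C)C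
F7 | step 6 | (2E,6E,10S)-10-{(2S,5R)-5-[(tert-butyldimethylsilyl)oxy]-4-oxo-2,3,4,5,6,7-hexahydro-1-benzofuran-2-yl}-10-hydroxy-2,6-dimethylundeca-2,6-dienoic acid | C/C(=C\CC[C@](C)(O)[C@@H]1CC2=C(CC[C@@H](O[Si](C)(C)C(C)(C)C)C2=O)O1)CC/C=C(\C)C(=O)O
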